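**Retrosynthetic overview**
1. Endgame: the target comes from acidolysis of two tert-butyl esters, oxidation at C14 and stepwise O-acylation (11-OBz, then 7-OAc) of a 7α,8β,11α,14-tetraol. The tetraol comes from an 8β-OH-directed double reduction of a 7,11-diketone.
2. Ring C (second and last ring): cut C9–C11 and C8–C14. C11 acts as a nitronate (masked acyl anion) that attacks the enone β-carbon C9. The α-silyloxy enolate released closes on the C14 aldehyde in the same flask, and a Nef reaction then reveals C11=O.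
3. The C11–C14 piece with the quaternary C13 comes from an auxiliary-controlled deconjugative addition of a tigloyl imide dienolate to nitroethylene.
4. Ring B (first ring) is the carbocycle of p-cresol: a dearomatising C10–C1 bond formation, then a desymmetrising Mukaiyama–Michael addition (C5–C4). Ring A is never closed, and both acid arms travel as tert-butyl esters.

Numbering: C1–C20 are those of the 2,3-seco-isopimarane skeleton. Ring B is C5–C10 and ring C is C8, C9, C11–C14. β is the face of the C10 methyl and α is the face of H5 and H9.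

Assumption: both silyl ketene acetals and a toluene solution of nitroethylene are taken as catalogue items, and the drawn enantiomers of the oxazaborolidine and of the oxazolidinone are taken to be the ones that give the drawn configurations (otherwise their antipodes are used).

**Step 1**
Reactants: 1 p-cresol; 2 1-tert-butoxy-1-(tert-butyldimethylsilyloxy)ethene
Product: 3 tert-butyl 2-(1-methyl-4-oxocyclohexa-2,5-dien-1-yl)acetate
Conditions: PhI(OAc)2 (1.1 equiv), 2 (3 equiv), CH2Cl2/(CF3)2CHOH 9:1, −40 °C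
Reagents that add atoms: none
Why: Proposed new method: two-electron oxidation by the trivalent-iodine reagent turns the normally nucleophilic para carbon of the phenol into a phenoxenium electrophile that the ketene silyl acetal captures at C10, as in the known oxidative dearomatising allylation of 4-alkylphenols with allylsilanes (3 is achiral, so no stereocentre is set).

**Step 2**
Reactants: 3 dienone; 4 1-tert-butoxy-2-methyl-1-(trimethylsilyloxy)prop-1-ene
Product: 6 ring B enone diester (10β-CH3; 5α-H), via silyl dienol ether 5 (not isolated)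
Conditions: 4 (1.5 equiv), (S)-3,3-diphenyl-1-(2-methylphenyl)tetrahydro-1H,3H-pyrrolo[1,2-c][1,3,2]oxazaborole (20 mol %) + (CF3SO2)2NH (20 mol %), Ph3PO (25 mol %), toluene, −20 °C; then 1 M HCl, THF
Reagents that add atoms: none
Why: Proposed new method: the Mukaiyama–Michael addition under a chiral cationic oxazaborolidine, known for this kind of ketene acetal with simple cyclic enones, is extended to a desymmetrisation in which the catalyst picks one enantiotopic enone arm and the nucleophile enters anti to the larger CH2CO2t-Bu group, fixing C10 and C5 in one event.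

**Step 3**
Reactants: 6 ring B enone diester
Product: 7 8α,9α-epoxy ketone
Conditions: t-BuOOH, DBU, CH2Cl2, 0 °C → rt
Reagents that add atoms: tert-butyl hydroperoxide, CC(C)(C)OO
Why: Weitz–Scheffer nucleophilic epoxidation of the only enone, with axial attack at C9 anti to the axial C10 methyl giving the α-epoxide, whose configuration is erased in step 4.

**Step 4**
Reactants: 7 epoxy ketone
Product: 8 8-triethylsilyloxy enone (2-silyloxycyclohex-2-enone)
Conditions: Et3SiOTf, Et3N, CH2Cl2, −20 °C → rt
Reagents that add atoms: triethylsilyl triflate, CC[Si](CC)(CC)OS(=O)(=O)C(F)(F)F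
Why: Proposed new method: silyl triflate activates the oxirane and the amine removes the ketone-acidified H8, so the C9–O bond breaks (E1cB type) and O8 is trapped regiospecifically as the enol silane, by analogy with the silyl triflate/amine isomerisation of epoxides to allylic silyl ethers and the base-induced epoxy ketone to diosphenol rearrangement.

**Step 5**
Reactants: 9 (E)-2-methylbut-2-enoyl chloride (tigloyl chloride); 10 (S)-4-isopropyl-1,3-oxazolidin-2-one
Product: 11 (S)-4-isopropyl-3-[(E)-2-methylbut-2-enoyl]oxazolidin-2-one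
Conditions: 10, n-BuLi, THF, −78 °C; then 9
Reagents that add atoms: none
Why: N-acylation of the lithiated Evans oxazolidinone, in which no new stereocentre is formed.

**Step 6**
Reactants: 11 tigloyl imide; 12 nitroethylene
Product: 14 (S)-4-isopropyl-3-[(R)-2-methyl-2-(2-nitroethyl)but-3-enoyl]oxazolidin-2-one, via sodium dienolate 13 (not isolated)
Conditions: NaN(SiMe3)2, THF, −78 °C; 12 (toluene solution), −78 °C; AcOH
Reagents that add atoms: sodium bis(trimethylsilyl)amide, C[Si](C)(C)[N-][Si](C)(C)C.[Na+] (its sodium stays only in 13)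
Why: γ-Deprotonation gives the chelated dienolate, which reacts at its α-carbon (deconjugative Evans-type Michael addition) on the face away from the isopropyl group, creating the quaternary C13 (R) and the vinyl group together.

**Step 7**
Reactants: 14 nitro imide
Product: 15 (R)-2-methyl-2-(2-nitroethyl)but-3-en-1-ol
Conditions: LiBH4, H2O (1 equiv), Et2O, 0 °C
Reagents that add atoms: none
Why: Reductive removal of the auxiliary with LiBH4 spares the aliphatic nitro group and the alkene and cannot touch the quaternary centre.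

**Step 8**
Reactants: 15 nitro alcohol
Product: 16 (R)-2-methyl-2-(2-nitroethyl)but-3-enal
Conditions: Dess–Martin periodinane, CH2Cl2, rt
Reagents that add atoms: none
Why: Dess–Martin oxidation of the neopentyl alcohol gives a non-enolisable aldehyde, so C13 cannot epimerise.

**Step 9 (key step)**
Reactants: 8 8-triethylsilyloxy enone; 16 nitro aldehyde
Product: 19 trans-fused 8β,14-dihydroxy-11-nitro-7-ketone, via Michael adduct 17 (not isolated), via silylated aldol 18 (not isolated)
Conditions: DBU (0.3 equiv), MeCN (2 M), rt, 48 h; then 1 M HCl, THF, 0 °C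
Reagents that add atoms: none
Why: Proposed new method: the nitronate of 16, a masked acyl anion at C11, adds reversibly to the electrophilic β-carbon C9 of 8 (nitro-Michael reaction) and the regiodefined α-silyloxy enolate so formed closes on the non-enolisable aldehyde (intramolecular aldol), so that under equilibration C11 and C14 sit equatorial on ring B (9α-H, trans-decalin) and O8 sits axial (8β) because a β-C14 would be syn-axial to the C10 methyl; the closest known reactions are nitroalkane additions to hindered enones such as isophorone and base-promoted nitro-Michael/aldol annulations.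

**Step 10**
Reactants: 19 nitro diol ketone
Product: 21 8β,14-dihydroxy-7,11-diketone, via silyl nitronate 20 (not isolated)
Conditions: Me3SiCl, Et3N, CH2Cl2, 0 °C; then m-CPBA, 0 °C
Reagents that add atoms: chlorotrimethylsilane, C[Si](C)(C)Cl (only in 20); m-chloroperbenzoic acid, OOC(=O)c1cccc(Cl)c1
Why: Nef reaction through the silyl nitronate, whose C=N bond the peracid cleaves faster than it epoxidises the monosubstituted alkene, unmasks the C11 ketone while C9 keeps its more stable equatorial arrangement.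

**Step 11**
Reactants: 21 dihydroxy diketone
Product: 22 7α,8β,11α,14-tetraol
Conditions: Me4NBH(OAc)3 (8 equiv), MeCN/AcOH 1:1, −20 °C
Reagents that add atoms: none
Why: Saksena–Evans hydroxyl-directed reduction, in which the acyloxyborohydride bound to the axial 8β-OH delivers hydride to the β-faces of C7 and C11 and so gives the 7α (trans to O8) and 11α (1,3-anti) alcohols.

**Step 12**
Reactants: 22 tetraol
Product: 23 11α-benzoate
Conditions: BzCl (1.1 equiv), pyridine, 0 °C
Reagents that add atoms: benzoyl chloride, O=C(Cl)c1ccccc1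
Why: Selective esterification, since the equatorial 11α-OH is acylated faster than the axial 7α-OH, the 14-OH flanked by two fully substituted carbons or the tertiary 8-OH.

**Step 13**
Reactants: 23 11α-benzoate
Product: 24 7α-acetate 11α-benzoate
Conditions: Ac2O (1.2 equiv), DMAP (cat.), pyridine, 0 °C
Reagents that add atoms: acetic anhydride, CC(=O)OC(C)=O
Why: DMAP-catalysed acetylation takes the 7α-OH because the 14-OH is doubly neopentyl and the 8-OH is tertiary, and the trans-diaxial 7,8-relationship blocks acyl migration.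

**Step 14**
Reactants: 24 7α-acetate 11α-benzoate
Product: 25 14-ketone di-tert-butyl ester
Conditions: Dess–Martin periodinane, CH2Cl2, rt
Reagents that add atoms: none
Why: Dess–Martin oxidation of the only remaining secondary alcohol gives the C14 ketone under neutral conditions that leave the tertiary 8-OH, both esters and the vinyl group alone.

**Step 15**
Reactants: 25 14-ketone di-tert-butyl ester
Product: 26 target CNP0315860.1
Conditions: CF3CO2H/CH2Cl2 1:2, 0 °C → rt
Reagents that add atoms: none
Why: Acidolysis (E1 loss of isobutene) of both tert-butyl esters frees the C2 and C3 acids without touching the acetate, the benzoate, the α-ketol or any stereocentre.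

**Compound list**

| No. | Name | SMILES | Role |
|---|---|---|---|
| 1 | p-cresol | Cc1ccc(O)cc1 | starting material |
| 2 | 1-tert-butoxy-1-(tert-butyldimethylsilyloxy)ethene | C=C(OC(C)(C)C)O[Si](C)(C)C(C)(C)C | starting material |
| 3 | tert-butyl 2-(1-methyl-4-oxocyclohexa-2,5-dien-1-yl)acetate | CC1(CC(=O)OC(C)(C)C)C=CC(=O)C=C1 | intermediate |
| 4 | 1-tert-butoxy-2-methyl-1-(trimethylsilyloxy)prop-1-ene | CC(C)=C(OC(C)(C)C)O[Si](C)(C)C | starting material |
| 5 | C7 trimethylsilyl dienol ether of 6 (6,8-diene) | C[Si](C)(C)OC1=C[C@@H](C(C)(C)C(=O)OC(C)(C)C)[C@](C)(CC(=O)OC(C)(C)C)C=C1 | intermediate |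
| 6 | ring B enone: 7-oxo-8-ene, 10β-CH3, 10α-CH2CO2t-Bu, 5β-C(CH3)2CO2t-Bu, 5α-H | O=C1C=C[C@@](C)(CC(=O)OC(C)(C)C)[C@H](C(C)(C)C(=O)OC(C)(C)C)C1 | intermediate |
| 7 | 8α,9α-epoxide of 6 | O=C1[C@H]2O[C@H]2[C@@](C)(CC(=O)OC(C)(C)C)[C@H](C(C)(C)C(=O)OC(C)(C)C)C1 | intermediate |
| 8 | 8-triethylsilyloxy-8-en-7-one | CC[Si](CC)(CC)OC1=C[C@@](C)(CC(=O)OC(C)(C)C)[C@H](C(C)(C)C(=O)OC(C)(C)C)CC1=O | intermediate |
| 9 | tigloyl chloride | C/C=C(\C)C(=O)Cl | starting material |
| 10 | (S)-4-isopropyl-1,3-oxazolidin-2-one | CC(C)[C@H]1COC(=O)N1 | starting material |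
| 11 | (S)-4-isopropyl-3-tigloyloxazolidin-2-one | C/C=C(\C)C(=O)N1[C@@H](C(C)C)COC1=O | intermediate |
| 12 | nitroethylene | C=C[N+](=O)[O-] | starting material |
| 13 | sodium dienolate of 11 | C=CC(C)=C([O-])N1[C@@H](C(C)C)COC1=O.[Na+] | intermediate |
| 14 | (S)-4-isopropyl-3-[(R)-2-methyl-2-(2-nitroethyl)but-3-enoyl]oxazolidin-2-one | O=C1OC[C@H](C(C)C)N1C(=O)[C@@](C)(C=C)CC[N+](=O)[O-] | intermediate |
| 15 | (R)-2-methyl-2-(2-nitroethyl)but-3-en-1-ol | OC[C@@](C)(C=C)CC[N+](=O)[O-] | intermediate |
| 16 | (R)-2-methyl-2-(2-nitroethyl)but-3-enal | O=C[C@@](C)(C=C)CC[N+](=O)[O-] | intermediate |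
| 17 | Michael adduct: 8-OTES 7-ketone with the C11(NO2)–C14 aldehyde chain equatorial at C9 (C8 and C11 epimers) | CC[Si](CC)(CC)OC1[C@H](C([N+](=O)[O-])C[C@](C)(C=C)C=O)[C@@](C)(CC(=O)OC(C)(C)C)[C@H](C(C)(C)C(=O)OC(C)(C)C)CC1=O | intermediate |
| 18 | 8β-OTES ether of 19 | C=C[C@@]1(C)CC([N+](=O)[O-])[C@@H]2[C@@](C)(CC(=O)OC(C)(C)C)[C@H](C(C)(C)C(=O)OC(C)(C)C)CC(=O)[C@@]2(O[Si](CC)(CC)CC)C1O | intermediate |
| 19 | trans-decalin: 7-oxo, 8β-OH, 9α-H, 11-NO2, 13β-CH3, 13α-vinyl, 14-OH (C11 and C14 configurations inconsequential) | C=C[C@@]1(C)CC([N+](=O)[O-])[C@@H]2[C@@](C)(CC(=O)OC(C)(C)C)[C@H](C(C)(C)C(=O)OC(C)(C)C)CC(=O)[C@@]2(O)C1O | intermediate |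
| 20 | C11 trimethylsilyl nitronate of 19 | C=C[C@@]1(C)CC(=[N+]([O-])O[Si](C)(C)C)[C@@H]2[C@@](C)(CC(=O)OC(C)(C)C)[C@H](C(C)(C)C(=O)OC(C)(C)C)CC(=O)[C@@]2(O)C1O | intermediate |
| 21 | 8β,14-dihydroxy-7,11-diketone | C=C[C@@]1(C)CC(=O)[C@@H]2[C@@](C)(CC(=O)OC(C)(C)C)[C@H](C(C)(C)C(=O)OC(C)(C)C)CC(=O)[C@@]2(O)C1O | intermediate |
| 22 | 7α,8β,11α,14-tetraol | C=C[C@@]1(C)C[C@@H](O)[C@@H]2[C@@](C)(CC(=O)OC(C)(C)C)[C@H](C(C)(C)C(=O)OC(C)(C)C)C[C@@H](O)[C@@]2(O)C1O | intermediate |
| 23 | 11α-benzoate of 22 | C=C[C@@]1(C)C[C@@H](OC(=O)c2ccccc2)[C@@H]2[C@@](C)(CC(=O)OC(C)(C)C)[C@H](C(C)(C)C(=O)OC(C)(C)C)C[C@@H](O)[C@@]2(O)C1O | intermediate |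
| 24 | 7α-acetate 11α-benzoate | C=C[C@@]1(C)C[C@@H](OC(=O)c2ccccc2)[C@@H]2[C@@](C)(CC(=O)OC(C)(C)C)[C@H](C(C)(C)C(=O)OC(C)(C)C)C[C@@H](OC(C)=O)[C@@]2(O)C1O | intermediate |
| 25 | 14-ketone, di-tert-butyl ester of the target | C=C[C@@]1(C)C[C@@H](OC(=O)c2ccccc2)[C@@H]2[C@@](C)(CC(=O)OC(C)(C)C)[C@H](C(C)(C)C(=O)OC(C)(C)C)C[C@@H](OC(C)=O)[C@@]2(O)C1=O | intermediate |
| 26 | CNP0315860.1 | C=C[C@@]1(C)C[C@@H](OC(=O)c2ccccc2)[C@@H]2[C@@](C)(CC(=O)O)[C@H](C(C)(C)C(=O)O)C[C@@H](OC(C)=O)[C@@]2(O)C1=O | target |

**Step count**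
Total step count: 15. Longest linear sequence: 11 (steps 1–4 and 9–15).

**Steps most likely to fail**

(a) Step 9, the annulation. The β-carbon C9 is neopentyl and the enone is deactivated by its silyloxy group, so the nitro-Michael step may not proceed. The fallback sets out from 6 (with 16) and comes back at 21.
- I2/pyridine converts 6 into the more electrophilic 2-iodoenone F6.
- DBU and 16 then give a Michael addition at C9. The nitronate oxygen next displaces iodide at C8, which gives the cis-fused isoxazoline N-oxide F7. C9–C11 and C8–O are therefore made together.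
- P(OMe)3 followed by Mo(CO)6 in wet MeCN cleaves the N–O bonds to the 8-hydroxy-7,11-diketo aldehyde F8.
- Catalytic camphorsulfonic acid closes C8–C14 through the enediol to give 21.

(b) Step 1, C–C bond formation on the phenoxenium ion. The ketene acetal may be solvolysed or oxidised first. The fallback sets out from 1 and comes back at 3.
- The precedented oxidative allylation (allyltrimethylsilane, PhI(OAc)2, (CF3)2CHOH) gives 4-allyl-4-methylcyclohexa-2,5-dienone F1.
- OsO4 (cat.)/NaIO4 cleaves only the electron-rich terminal alkene to the aldehyde F2.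
- NaClO2/NaH2PO4 oxidises it to the dienone acetic acid F3.
- tert-Butyl 2,2,2-trichloroacetimidate esterifies F3 to 3.

(c) Step 4, epoxy ketone to silyloxy enone. Enol silane formation toward C6 or skeletal rearrangement at the neopentyl C9 may compete. The fallback sets out from 6 and comes back at 8.
- OsO4 (cat.)/N-methylmorpholine N-oxide gives the 8α,9α-diol F4.
- Et3SiCl/imidazole silylates only the less hindered, more acidic 8-OH to give the 8-O-triethylsilyl ether F5.
- MsCl/Et3N eliminates the 9-OH of this β-hydroxy ketone regiospecifically to 8.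

**Further compounds**
F1 | step 1 | 4-allyl-4-methylcyclohexa-2,5-dienone | C=CCC1(C)C=CC(=O)C=C1
F2 | step 1 | 2-(1-methyl-4-oxocyclohexa-2,5-dien-1-yl)acetaldehyde | O=CCC1(C)C=CC(=O)C=C1
F3 | step 1 | 2-(1-methyl-4-oxocyclohexa-2,5-dien-1-yl)acetic acid | O=C(O)CC1(C)C=CC(=O)C=C1
F4 | step 4 | 8α,9α-diol of 6 | O=C1[C@@H](O)[C@@H](O)[C@@](C)(CC(=O)OC(C)(C)C)[C@H](C(C)(C)C(=O)OC(C)(C)C)C1
F5 | step 4 | 8-O-triethylsilyl ether of F4 | O=C1[C@@H](O[Si](CC)(CC)CC)[C@@H](O)[C@@](C)(CC(=O)OC(C)(C)C)[C@H](C(C)(C)C(=O)OC(C)(C)C)C1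
F6 | step 9 | 8-iodo enone (2-iodoenone from 6) | O=C1C(I)=C[C@@](C)(CC(=O)OC(C)(C)C)[C@H](C(C)(C)C(=O)OC(C)(C)C)C1
F7 | step 9 | cis-fused isoxazoline N-oxide (O on C8, C11 on C9) | O=C1C2O[N+]([O-])=C(C[C@](C)(C=C)C=O)C2[C@@](C)(CC(=O)OC(C)(C)C)[C@H](C(C)(C)C(=O)OC(C)(C)C)C1
F8 | step 9 | 8-hydroxy-7,11-diketo aldehyde | O=C1C(O)C(C(=O)C[C@](C)(C=C)C=O)[C@@](C)(CC(=O)OC(C)(C)C)[C@H](C(C)(C)C(=O)OC(C)(C)C)C1
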